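**Plan**

- Labels: ring A is the cyclopentane, and its two functional atoms are named in words: the ring-A quaternary carbon (methyl-bearing, bonded to ring B) and its neighbour, the ring-A methylidene carbon (an oxygen-bearing carbon until step 17). Ring B is the cyclohexene (B1 quaternary, B2 CH2, B3=B4 with the methyl on B4, B5 the carbinol carbon, B6 CH2).
- Enabling feature: B1 is a methyl-bearing quaternary carbon, 1,3 to the oxygenated B5 and bonded to the ring-A quaternary carbon. A tertiary B1 radical, made from a 1,1-disubstituted alkene whose CH2 becomes the B1 methyl, can therefore close ring B at B1–B2 onto a vinyl ketone (B2=B3–B4=O) while B5 steers the new centre.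
- Retrosynthetic cuts, in order: caffeate C–O at B5; the exocyclic C=CH2 of ring A; B4–CH3; B1–B2 (opens ring B); B3–B4; B1–B6; the B1 methyl carbon; the methyl on the ring-A quaternary carbon.
- Forward: ring A is there from the start; its quaternary carbon is made by methylation and the ester carbon becomes B1; the chain grows by B1–B6 (alkenyl metal plus glycidic ester) and B4–B3 (vinyl Grignard); ring B closes at B1–B2; then the B4 methyl, the caffeate at B5 and the ring-A methylidene.
- Stereochemistry: the ring-A carbinol centre from asymmetric hydrogenation is relayed to the ring-A quaternary carbon by dianion methylation and later erased; B5 comes from methyl (S)-glycidate; B1 is set from B5 in the ring closure; the E-alkene comes with caffeic acid.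

Key step: step 10

Remark: TBS = tert-butyldimethylsilyl, Tris = 2,4,6-triisopropylbenzenesulfonyl; both oxygens travel as silyl ethers because a benzylic ether on the ring-A or B5 oxygen would put a weak C–H bond five atoms from the B1 radical, and RuCl2[(R)-BINAP] is assumed to give the 2R carbinol in step 1 as it does for simple β-keto esters.

**Route**

Step 1
Reactants: 1 ethyl 2-oxocyclopentane-1-carboxylate
Product: 2 ethyl (1R,2R)-2-hydroxycyclopentane-1-carboxylate
Conditions: H2 (100 atm), RuCl2[(R)-BINAP] (cat.), CH2Cl2, 50 °C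
Reagents that add atoms: none
Why: Noyori asymmetric hydrogenation under dynamic kinetic resolution, in which the keto ester epimerises faster than it is reduced and RuCl2[(R)-BINAP] fixes the carbinol carbon (the future ring-A methylidene carbon) as R, the only centre of 2 that survives step 2.

Step 2
Reactants: 2 ethyl (1R,2R)-2-hydroxycyclopentane-1-carboxylate
Product: 4 ethyl (1S,2R)-2-hydroxy-1-methylcyclopentane-1-carboxylate, via dilithium alkoxide–enolate 3 (not isolated)
Conditions: LiN(i-Pr)2 (2.2 equiv), THF, −78 → −20 °C; MeI, DMPU, −78 → 0 °C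
Reagents that add atoms: iodomethane, CI
Why: Fráter–Seebach alkylation, in which the chelated dianion is methylated on the ring face away from the O–Li group, so the new methyl on the ring-A quaternary carbon ends up trans and the ester cis to the ring-A oxygen.

Step 3
Reactants: 4 ethyl (1S,2R)-2-hydroxy-1-methylcyclopentane-1-carboxylate
Product: 5 ethyl (1S,2R)-2-(TBSO)-1-methylcyclopentane-1-carboxylate
Conditions: TBSOTf, 2,6-lutidine, CH2Cl2, 0 °C → rt
Reagents that add atoms: tert-butyldimethylsilyl trifluoromethanesulfonate, CC(C)(C)[Si](C)(C)OS(=O)(=O)C(F)(F)F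
Why: Silyl triflate silylation is the standard way to protect a hindered secondary alcohol next to a quaternary carbon, and no stereocentre is touched.

Step 4
Reactants: 5 ethyl (1S,2R)-2-(TBSO)-1-methylcyclopentane-1-carboxylate
Product: 7 1-[(1S,2R)-2-(TBSO)-1-methylcyclopentyl]ethan-1-one, via lithium enolate of the α-silyl ketone 6 (not isolated)
Conditions: Me3SiCH2Li (2.5 equiv), pentane/THF, 0 °C → rt; then MeOH, rt; aq. NH4Cl
Reagents that add atoms: (trimethylsilyl)methyllithium, [Li]C[Si](C)(C)C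
Why: Known ester-to-methyl-ketone conversion, in which acyl substitution gives an α-silyl ketone that the second equivalent deprotonates at once (so no tertiary alcohol forms) and methanol then cleaves the C–Si bond; the ring-A quaternary carbon cannot epimerise.

Step 5
Reactants: 7 1-[(1S,2R)-2-(TBSO)-1-methylcyclopentyl]ethan-1-one
Product: 8 N'-[(1E)-1-[(1R,2R)-2-(TBSO)-1-methylcyclopentyl]ethylidene]-2,4,6-tri(propan-2-yl)benzenesulfonohydrazide
Conditions: TrisNHNH2, HCl (cat.), THF, rt
Reagents that add atoms: 2,4,6-triisopropylbenzenesulfonohydrazide, CC(C)c1cc(C(C)C)c(S(=O)(=O)NN)c(C(C)C)c1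
Why: Hydrazone condensation places the sulfonamide nitrogen anti to the tert-alkyl group, that is syn to the methyl group that must be deprotonated next.

Step 6
Reactants: 8 N'-[(1E)-1-[(1R,2R)-2-(TBSO)-1-methylcyclopentyl]ethylidene]-2,4,6-tri(propan-2-yl)benzenesulfonohydrazide; 9 methyl (2S)-oxirane-2-carboxylate
Product: 12 methyl (2S)-2-hydroxy-4-[(1R,2R)-2-(TBSO)-1-methylcyclopentyl]pent-4-enoate, via alkenyllithium 10 (not isolated), via alkenylmagnesium bromide 11 (not isolated)
Conditions: n-BuLi (2.1 equiv), THF, −78 → 0 °C (10 min), then −78 °C; MgBr2·OEt2; CuI (15 mol %), 9, −40 → −20 °C; aq. NH4Cl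
Reagents that add atoms: none
Why: Shapiro reaction (the dianion loses sulfinate and dinitrogen, and only the methyl group can be deprotonated) followed by transmetalation to magnesium and monovalent-copper-catalysed SN2 opening of the glycidic ester at its unsubstituted ring CH2, a known reaction of alkenyl Grignard reagents that forms B1–B6 and leaves the B5 stereocentre of 9 untouched.

Step 7
Reactants: 12 methyl (2S)-2-hydroxy-4-[(1R,2R)-2-(TBSO)-1-methylcyclopentyl]pent-4-enoate
Product: 13 methyl (2S)-2-(TBSO)-4-[(1R,2R)-2-(TBSO)-1-methylcyclopentyl]pent-4-enoate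
Conditions: TBSCl, imidazole, DMF, rt
Reagents that add atoms: tert-butyldimethylsilyl chloride, CC(C)(C)[Si](C)(C)Cl
Why: Standard silylation of an α-hydroxy ester under weakly basic conditions that do not epimerise B5.

Step 8
Reactants: 13 methyl (2S)-2-(TBSO)-4-[(1R,2R)-2-(TBSO)-1-methylcyclopentyl]pent-4-enoate
Product: 14 (2S)-2-(TBSO)-4-[(1R,2R)-2-(TBSO)-1-methylcyclopentyl]-N-methoxy-N-methylpent-4-enamide
Conditions: MeNH(OMe)·HCl, i-PrMgCl, THF, −20 → 0 °C
Reagents that add atoms: N,O-dimethylhydroxylamine hydrochloride, CNOC.Cl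
Why: Direct aminolysis of the methyl ester by the chloromagnesium amide (Weinreb amide formation) is routine for α-silyloxy esters and does not enolise B5 at this temperature.

Step 9
Reactants: 14 (2S)-2-(TBSO)-4-[(1R,2R)-2-(TBSO)-1-methylcyclopentyl]-N-methoxy-N-methylpent-4-enamide
Product: 16 (4S)-4-(TBSO)-6-[(1R,2R)-2-(TBSO)-1-methylcyclopentyl]hepta-1,6-dien-3-one, via magnesium hemiaminal chelate 15 (not isolated)
Conditions: CH2=CHMgBr, THF, −78 → 0 °C; inverse quench into cold 1 M HCl
Reagents that add atoms: vinylmagnesium bromide, C=C[Mg]Br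
Why: Weinreb ketone synthesis, in which the stable magnesium chelate prevents a second addition and the acidic inverse quench protonates the released amine so that it cannot add to the vinyl ketone.

Step 10
Reactants: 16 (4S)-4-(TBSO)-6-[(1R,2R)-2-(TBSO)-1-methylcyclopentyl]hepta-1,6-dien-3-one
Product: 17 (2S,4S)-2-(TBSO)-4-[(1R,2R)-2-(TBSO)-1-methylcyclopentyl]-4-methylcyclohexan-1-one
Conditions: Fe(acac)3 (0.3 equiv), PhSiH3 (2.5 equiv), EtOH/ethylene glycol (5:1), 60 °C, 0.02 M
Reagents that add atoms: none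
Why: The iron hydride formed from Fe(acac)3 and PhSiH3 transfers a hydrogen atom to the CH2 terminus of the 1,1-disubstituted alkene, which creates the tertiary B1 radical and the B1 methyl; the radical adds to the unsubstituted β-carbon B2 of the vinyl ketone, and the α-keto radical is reduced by divalent iron and protonated by ethanol. The closest known reaction type is the iron-hydride olefin–enone reductive coupling (hydrogen-atom-transfer Giese reaction), here intramolecular, which is established for building hindered quaternary carbons. Ring B closes in the 6-endo-trig mode, because 5-exo attack at the α-carbon B3 is polarity-mismatched and would leave a primary radical. The new stereocentre B1 is controlled by B5 through a chair-like transition state with the B5 silyloxy group equatorial and the bulky ring-A substituent of the planar radical carbon pseudo-equatorial (methyl pseudo-axial), which places ring A cis to the B5 oxygen as in the target. The step needs hydrogen-atom transfer to one alkene only and 1,3-diastereoselection: the first is secured because the ring-A oxygen-bearing carbon is still a silyl ether carbinol (its methylidene comes only in step 17) and the electron-poor vinyl ketone is a poor hydrogen-atom acceptor, the second by the fixed S configuration at B5 and the size difference between methyl and ring A, while the silyl ethers offer no weak C–H bond five atoms from the radical.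

Step 11
Reactants: 17 (2S,4S)-2-(TBSO)-4-[(1R,2R)-2-(TBSO)-1-methylcyclopentyl]-4-methylcyclohexan-1-one
Product: 19 (4S,6S)-6-(TBSO)-4-[(1R,2R)-2-(TBSO)-1-methylcyclopentyl]-4-methylcyclohex-1-en-1-yl trifluoromethanesulfonate, via potassium enolate 18 (not isolated)
Conditions: KN(SiMe3)2, THF, −78 °C; PhNTf2, −78 → −40 °C; aq. NH4Cl
Reagents that add atoms: N-phenylbis(trifluoromethanesulfonimide), O=S(=O)(N(c1ccccc1)S(=O)(=O)C(F)(F)F)C(F)(F)F
Why: Kinetic deprotonation by the bulky amide takes the unhindered B3 methylene and not the silyloxy-bearing B5 methine, as is usual for α-silyloxy ketones, and O-triflation of the enolate fixes the double bond at B3=B4 without epimerising B5.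

Step 12
Reactants: 19 (4S,6S)-6-(TBSO)-4-[(1R,2R)-2-(TBSO)-1-methylcyclopentyl]-4-methylcyclohex-1-en-1-yl trifluoromethanesulfonate
Product: 20 tert-butyl{[(1S,5S)-5-[(1R,2R)-2-(TBSO)-1-methylcyclopentyl]-2,5-dimethylcyclohex-2-en-1-yl]oxy}dimethylsilane
Conditions: MeMgBr, Fe(acac)3 (5 mol %), THF/NMP, −30 → 0 °C
Reagents that add atoms: methylmagnesium bromide, C[Mg]Br
Why: Iron-catalysed Kumada-type coupling of alkenyl triflates with methyl Grignard reagents is well established and installs the B4 methyl without moving the double bond or touching the silyl ethers.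

Step 13
Reactants: 20 tert-butyl{[(1S,5S)-5-[(1R,2R)-2-(TBSO)-1-methylcyclopentyl]-2,5-dimethylcyclohex-2-en-1-yl]oxy}dimethylsilane
Product: 21 (1S,5S)-5-[(1R,2R)-2-hydroxy-1-methylcyclopentyl]-2,5-dimethylcyclohex-2-en-1-ol
Conditions: Bu4NF (excess), THF, 60 °C
Reagents that add atoms: none
Why: Fluoride cleaves both silyl ethers, heating being needed only for the hindered ring-A ether, and nothing else in 20 is fluoride-sensitive.

Step 14
Reactants: 22 caffeic acid, (2E)-3-(3,4-dihydroxyphenyl)prop-2-enoic acid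
Product: 24 (2E)-3-[3,4-bis(TBSO)phenyl]prop-2-enoic acid, via tris-silylated caffeate 23 (not isolated)
Conditions: TBSCl (3.3 equiv), imidazole, DMF, rt; then AcOH/THF/H2O (3:1:1), rt
Reagents that add atoms: tert-butyldimethylsilyl chloride, CC(C)(C)[Si](C)(C)Cl
Why: Exhaustive silylation followed by selective hydrolysis of the far more labile silyl ester leaves the two aryl silyl ethers and the free acid with the E-alkene unchanged.

Step 15
Reactants: 21 (1S,5S)-5-[(1R,2R)-2-hydroxy-1-methylcyclopentyl]-2,5-dimethylcyclohex-2-en-1-ol; 24 (2E)-3-[3,4-bis(TBSO)phenyl]prop-2-enoic acid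
Product: 25 (1S,5S)-5-[(1R,2R)-2-hydroxy-1-methylcyclopentyl]-2,5-dimethylcyclohex-2-en-1-yl (2E)-3-[3,4-bis(TBSO)phenyl]prop-2-enoate
Conditions: 24 (1.05 equiv), EDC·HCl, DMAP (0.2 equiv), CH2Cl2, 0 °C → rt
Reagents that add atoms: none
Why: Steglich esterification acylates the allylic B5 hydroxyl, whereas the ring-A hydroxyl, wedged against the ring-A quaternary carbon and the quaternary B1 behind it, should be too hindered to compete with one equivalent of acid.

Step 16
Reactants: 25 (1S,5S)-5-[(1R,2R)-2-hydroxy-1-methylcyclopentyl]-2,5-dimethylcyclohex-2-en-1-yl (2E)-3-[3,4-bis(TBSO)phenyl]prop-2-enoate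
Product: 26 (1S,5S)-2,5-dimethyl-5-[(1R)-1-methyl-2-oxocyclopentyl]cyclohex-2-en-1-yl (2E)-3-[3,4-bis(TBSO)phenyl]prop-2-enoate
Conditions: Dess–Martin periodinane, NaHCO3, CH2Cl2, rt
Reagents that add atoms: none
Why: Dess–Martin oxidation converts the hindered secondary alcohol into the ketone under neutral conditions that spare the enoate, the alkene and the aryl silyl ethers.

Step 17
Reactants: 26 (1S,5S)-2,5-dimethyl-5-[(1R)-1-methyl-2-oxocyclopentyl]cyclohex-2-en-1-yl (2E)-3-[3,4-bis(TBSO)phenyl]prop-2-enoate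
Product: 27 (1S,5S)-2,5-dimethyl-5-[(1S)-1-methyl-2-methylidenecyclopentyl]cyclohex-2-en-1-yl (2E)-3-[3,4-bis(TBSO)phenyl]prop-2-enoate
Conditions: Zn, CH2Br2, TiCl4, THF, −40 → 5 °C (pre-formed reagent); then 26, CH2Cl2, 0 °C → rt
Reagents that add atoms: dibromomethane, BrCBr
Why: Takai–Lombardo methylenation uses a non-basic methylene reagent made from Zn, CH2Br2 and TiCl4 that converts hindered, enolisable ketones into methylidene groups and leaves esters alone, whereas a phosphorus ylide would add to the enoate; the ring-A quaternary carbon cannot epimerise.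

Step 18
Reactants: 27 (1S,5S)-2,5-dimethyl-5-[(1S)-1-methyl-2-methylidenecyclopentyl]cyclohex-2-en-1-yl (2E)-3-[3,4-bis(TBSO)phenyl]prop-2-enoate
Product: 28 (1S,5S)-2,5-dimethyl-5-[(1S)-1-methyl-2-methylidenecyclopentyl]cyclohex-2-en-1-yl (2E)-3-(3,4-dihydroxyphenyl)prop-2-enoate
Conditions: Bu4NF, AcOH (1:1), THF, 0 °C
Reagents that add atoms: none
Why: Fluoride removes the two aryl silyl ethers, and the acetic acid buffer keeps the allylic ester and the free catechol away from basic conditions.

**Compound list**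

1 | ethyl 2-oxocyclopentane-1-carboxylate | CCOC(=O)C1CCCC1=O | starting material
2 | ethyl (1R,2R)-2-hydroxycyclopentane-1-carboxylate | CCOC(=O)[C@@H]1CCC[C@H]1O | intermediate
3 | dilithium alkoxide–enolate of 2 | [Li+].[Li+].CCOC([O-])=C1CCC[C@H]1[O-] | intermediate (not isolated)
4 | ethyl (1S,2R)-2-hydroxy-1-methylcyclopentane-1-carboxylate | CCOC(=O)[C@@]1(C)CCC[C@H]1O | intermediate
5 | ethyl (1S,2R)-2-(TBSO)-1-methylcyclopentane-1-carboxylate | CCOC(=O)[C@@]1(C)CCC[C@H]1O[Si](C)(C)C(C)(C)C | intermediate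
6 | lithium enolate of 1-[(1S,2R)-2-(TBSO)-1-methylcyclopentyl]-2-(trimethylsilyl)ethan-1-one | [Li+].C[Si](C)(C)C=C([O-])[C@@]1(C)CCC[C@H]1O[Si](C)(C)C(C)(C)C | intermediate (not isolated)
7 | 1-[(1S,2R)-2-(TBSO)-1-methylcyclopentyl]ethan-1-one | CC(=O)[C@@]1(C)CCC[C@H]1O[Si](C)(C)C(C)(C)C | intermediate
8 | N'-[(1E)-1-[(1R,2R)-2-(TBSO)-1-methylcyclopentyl]ethylidene]-2,4,6-tri(propan-2-yl)benzenesulfonohydrazide | C/C(=N\NS(=O)(=O)c1c(C(C)C)cc(C(C)C)cc1C(C)C)[C@@]1(C)CCC[C@H]1O[Si](C)(C)C(C)(C)C | intermediate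
9 | methyl (2S)-oxirane-2-carboxylate (methyl (S)-glycidate) | COC(=O)[C@@H]1CO1 | starting material
10 | {1-[(1R,2R)-2-(TBSO)-1-methylcyclopentyl]ethenyl}lithium | [Li]C(=C)[C@@]1(C)CCC[C@H]1O[Si](C)(C)C(C)(C)C | intermediate (not isolated)
11 | alkenylmagnesium bromide corresponding to 10 (ring stereocentres unchanged) | Br[Mg]C(=C)[C@@]1(C)CCC[C@H]1O[Si](C)(C)C(C)(C)C | intermediate (not isolated)
12 | methyl (2S)-2-hydroxy-4-[(1R,2R)-2-(TBSO)-1-methylcyclopentyl]pent-4-enoate | COC(=O)[C@@H](O)CC(=C)[C@@]1(C)CCC[C@H]1O[Si](C)(C)C(C)(C)C | intermediate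
13 | methyl (2S)-2-(TBSO)-4-[(1R,2R)-2-(TBSO)-1-methylcyclopentyl]pent-4-enoate | COC(=O)[C@@H](O[Si](C)(C)C(C)(C)C)CC(=C)[C@@]1(C)CCC[C@H]1O[Si](C)(C)C(C)(C)C | intermediate
14 | (2S)-2-(TBSO)-4-[(1R,2R)-2-(TBSO)-1-methylcyclopentyl]-N-methoxy-N-methylpent-4-enamide | CON(C)C(=O)[C@@H](O[Si](C)(C)C(C)(C)C)CC(=C)[C@@]1(C)CCC[C@H]1O[Si](C)(C)C(C)(C)C | intermediate
15 | bromomagnesium hemiaminal alkoxide (chelate) from 14 and the vinyl Grignard reagent | C=CC(O[Mg]Br)(N(C)OC)[C@@H](O[Si](C)(C)C(C)(C)C)CC(=C)[C@@]1(C)CCC[C@H]1O[Si](C)(C)C(C)(C)C | intermediate (not isolated)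
16 | (4S)-4-(TBSO)-6-[(1R,2R)-2-(TBSO)-1-methylcyclopentyl]hepta-1,6-dien-3-one | C=CC(=O)[C@@H](O[Si](C)(C)C(C)(C)C)CC(=C)[C@@]1(C)CCC[C@H]1O[Si](C)(C)C(C)(C)C | intermediate
17 | (2S,4S)-2-(TBSO)-4-[(1R,2R)-2-(TBSO)-1-methylcyclopentyl]-4-methylcyclohexan-1-one | CC(C)(C)[Si](C)(C)O[C@@H]1CCC[C@]1(C)[C@@]1(C)CCC(=O)[C@@H](O[Si](C)(C)C(C)(C)C)C1 | intermediate
18 | potassium enolate of 17 (B3=B4 enolate) | [K+].CC(C)(C)[Si](C)(C)O[C@@H]1CCC[C@]1(C)[C@@]1(C)CC=C([O-])[C@@H](O[Si](C)(C)C(C)(C)C)C1 | intermediate (not isolated)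
19 | (4S,6S)-6-(TBSO)-4-[(1R,2R)-2-(TBSO)-1-methylcyclopentyl]-4-methylcyclohex-1-en-1-yl trifluoromethanesulfonate | CC(C)(C)[Si](C)(C)O[C@@H]1CCC[C@]1(C)[C@@]1(C)CC=C(OS(=O)(=O)C(F)(F)F)[C@@H](O[Si](C)(C)C(C)(C)C)C1 | intermediate
20 | tert-butyl{[(1S,5S)-5-[(1R,2R)-2-(TBSO)-1-methylcyclopentyl]-2,5-dimethylcyclohex-2-en-1-yl]oxy}dimethylsilane | CC(C)(C)[Si](C)(C)O[C@@H]1CCC[C@]1(C)[C@@]1(C)CC=C(C)[C@@H](O[Si](C)(C)C(C)(C)C)C1 | intermediate
21 | (1S,5S)-5-[(1R,2R)-2-hydroxy-1-methylcyclopentyl]-2,5-dimethylcyclohex-2-en-1-ol | O[C@@H]1CCC[C@]1(C)[C@@]1(C)CC=C(C)[C@@H](O)C1 | intermediate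
22 | caffeic acid, (2E)-3-(3,4-dihydroxyphenyl)prop-2-enoic acid | OC(=O)/C=C/c1ccc(O)c(O)c1 | starting material
23 | tert-butyldimethylsilyl (2E)-3-[3,4-bis(TBSO)phenyl]prop-2-enoate | CC(C)(C)[Si](C)(C)OC(=O)/C=C/c1ccc(O[Si](C)(C)C(C)(C)C)c(O[Si](C)(C)C(C)(C)C)c1 | intermediate (not isolated)
24 | (2E)-3-[3,4-bis(TBSO)phenyl]prop-2-enoic acid | OC(=O)/C=C/c1ccc(O[Si](C)(C)C(C)(C)C)c(O[Si](C)(C)C(C)(C)C)c1 | intermediate
25 | (1S,5S)-5-[(1R,2R)-2-hydroxy-1-methylcyclopentyl]-2,5-dimethylcyclohex-2-en-1-yl (2E)-3-[3,4-bis(TBSO)phenyl]prop-2-enoate | O[C@@H]1CCC[C@]1(C)[C@@]1(C)CC=C(C)[C@@H](OC(=O)/C=C/c2ccc(O[Si](C)(C)C(C)(C)C)c(O[Si](C)(C)C(C)(C)C)c2)C1 | intermediate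
26 | (1S,5S)-2,5-dimethyl-5-[(1R)-1-methyl-2-oxocyclopentyl]cyclohex-2-en-1-yl (2E)-3-[3,4-bis(TBSO)phenyl]prop-2-enoate | O=C1CCC[C@]1(C)[C@@]1(C)CC=C(C)[C@@H](OC(=O)/C=C/c2ccc(O[Si](C)(C)C(C)(C)C)c(O[Si](C)(C)C(C)(C)C)c2)C1 | intermediate
27 | (1S,5S)-2,5-dimethyl-5-[(1S)-1-methyl-2-methylidenecyclopentyl]cyclohex-2-en-1-yl (2E)-3-[3,4-bis(TBSO)phenyl]prop-2-enoate | C=C1CCC[C@]1(C)[C@@]1(C)CC=C(C)[C@@H](OC(=O)/C=C/c2ccc(O[Si](C)(C)C(C)(C)C)c(O[Si](C)(C)C(C)(C)C)c2)C1 | intermediate
28 | (1S,5S)-2,5-dimethyl-5-[(1S)-1-methyl-2-methylidenecyclopentyl]cyclohex-2-en-1-yl (2E)-3-(3,4-dihydroxyphenyl)prop-2-enoate | C=C1CCC[C@]1(C)[C@@]1(C)CC=C(C)[C@@H](OC(=O)/C=C/c2ccc(O)c(O)c2)C1 | target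

**Step count and risks**

Total: 18 steps. Longest linear sequence: 17 steps (steps 1–13 and 15–18; step 14 prepares the acid).

Steps most likely to fail:

1. Step 10. The iron hydride may transfer hydrogen to the vinyl ketone, or the hindered tertiary radical may be reduced before the comparatively slow 6-endo closure, so that the alkene is merely hydrogenated. A weak preference for the chair with the equatorial silyloxy group would also erode face selectivity at B1; the B1 epimers are diastereomers and would have to be separated at 17. The fallback sets out from Weinreb amide 14 and comes back at ketone 17. Cobalt-catalysed Markovnikov radical hydrochlorination of the alkene (Co(BF4)2·6H2O with N,N'-bis(3,5-di-tert-butylsalicylidene)-1,1,2,2-tetramethylethylenediamine, TsCl, PhSiH3, EtOH, rt), done before any acceptor alkene is present, would give the tertiary chloride (2S)-2-(TBSO)-4-chloro-4-[(1S,2R)-2-(TBSO)-1-methylcyclopentyl]-N-methoxy-N-methylpentanamide F1. Vinylmagnesium bromide would convert it into the chloro enone (4S)-4-(TBSO)-6-chloro-6-[(1S,2R)-2-(TBSO)-1-methylcyclopentyl]hept-1-en-3-one F2. Slow addition of Bu3SnH with AIBN in benzene at 80 °C would then generate the same B1 radical by chlorine abstraction at low hydride concentration and cyclise it to 17.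

2. Step 6. The alkenyllithium has to be formed at 0 °C, where 1,4-migration of the silyl group from the ring-A oxygen to the carbanion, or proton abstraction from the solvent, can consume it before transmetalation. The fallback sets out from ketone 7 and comes back at hydroxy ester 12. Hydrazine hydrate and Et3N in ethanol would give the hydrazone (E)-{1-[(1R,2R)-2-(TBSO)-1-methylcyclopentyl]ethylidene}hydrazine F3. Iodine and tetramethylguanidine (Barton vinyl iodide synthesis) would give the alkenyl iodide tert-butyl{[(1R,2S)-2-(1-iodoethenyl)-2-methylcyclopentyl]oxy}dimethylsilane F4. Iodine–magnesium exchange with i-PrMgCl·LiCl would give the alkenylmagnesium chloride F5 without any organolithium, and CuI-catalysed opening of 9 would give 12.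

3. Step 17. Methylenation of a ketone flanked by two adjoining quaternary carbons may stall, and prolonged exposure to the Lewis-acidic reagent may damage the allylic ester. The fallback sets out from diol 21 and comes back at ester 27, doing the methylenation before the acid is attached. Selective silylation of the unhindered B5 hydroxyl (TBSCl, imidazole) would give (1R,2R)-2-[(1S,5S)-5-(TBSO)-1,4-dimethylcyclohex-3-en-1-yl]-2-methylcyclopentan-1-ol F6. Dess–Martin oxidation would give the ketone (2R)-2-[(1S,5S)-5-(TBSO)-1,4-dimethylcyclohex-3-en-1-yl]-2-methylcyclopentan-1-one F7. Wittig methylenation (Ph3PCH3Br, KOt-Bu, toluene, 90 °C), now free of any ester, would give tert-butyl{[(1S,5S)-2,5-dimethyl-5-[(1S)-1-methyl-2-methylidenecyclopentyl]cyclohex-2-en-1-yl]oxy}dimethylsilane F8. Bu4NF would release the allylic alcohol (1S,5S)-2,5-dimethyl-5-[(1S)-1-methyl-2-methylidenecyclopentyl]cyclohex-2-en-1-ol F9, and Steglich esterification with 24 would give 27.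

**Further compounds**

F1 | step 10 | (2S)-2-(TBSO)-4-chloro-4-[(1S,2R)-2-(TBSO)-1-methylcyclopentyl]-N-methoxy-N-methylpentanamide (both C-4 epimers) | CON(C)C(=O)[C@@H](O[Si](C)(C)C(C)(C)C)CC(C)(Cl)[C@@]1(C)CCC[C@H]1O[Si](C)(C)C(C)(C)C
F2 | step 10 | (4S)-4-(TBSO)-6-chloro-6-[(1S,2R)-2-(TBSO)-1-methylcyclopentyl]hept-1-en-3-one (both C-6 epimers) | C=CC(=O)[C@@H](O[Si](C)(C)C(C)(C)C)CC(C)(Cl)[C@@]1(C)CCC[C@H]1O[Si](C)(C)C(C)(C)C
F3 | step 6 | (E)-{1-[(1R,2R)-2-(TBSO)-1-methylcyclopentyl]ethylidene}hydrazine | C/C(=N\N)[C@@]1(C)CCC[C@H]1O[Si](C)(C)C(C)(C)C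
F4 | step 6 | tert-butyl{[(1R,2S)-2-(1-iodoethenyl)-2-methylcyclopentyl]oxy}dimethylsilane | IC(=C)[C@@]1(C)CCC[C@H]1O[Si](C)(C)C(C)(C)C
F5 | step 6 | alkenylmagnesium chloride from F4 (ring stereocentres unchanged) | Cl[Mg]C(=C)[C@@]1(C)CCC[C@H]1O[Si](C)(C)C(C)(C)C
F6 | step 17 | (1R,2R)-2-[(1S,5S)-5-(TBSO)-1,4-dimethylcyclohex-3-en-1-yl]-2-methylcyclopentan-1-ol | O[C@@H]1CCC[C@]1(C)[C@@]1(C)CC=C(C)[C@@H](O[Si](C)(C)C(C)(C)C)C1
F7 | step 17 | (2R)-2-[(1S,5S)-5-(TBSO)-1,4-dimethylcyclohex-3-en-1-yl]-2-methylcyclopentan-1-one | O=C1CCC[C@]1(C)[C@@]1(C)CC=C(C)[C@@H](O[Si](C)(C)C(C)(C)C)C1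
F8 | step 17 | tert-butyl{[(1S,5S)-2,5-dimethyl-5-[(1S)-1-methyl-2-methylidenecyclopentyl]cyclohex-2-en-1-yl]oxy}dimethylsilane | C=C1CCC[C@]1(C)[C@@]1(C)CC=C(C)[C@@H](O[Si](C)(C)C(C)(C)C)C1
F9 | step 17 | (1S,5S)-2,5-dimethyl-5-[(1S)-1-methyl-2-methylidenecyclopentyl]cyclohex-2-en-1-ol | C=C1CCC[C@]1(C)[C@@]1(C)CC=C(C)[C@@H](O)C1
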